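**Plan**
- Retrosynthesis: the methacrylate (C14–O), the two acetates (C6–O, C1–O) and the exocyclic C11=C13 are late functional-group changes. The lactone C12–O8 bond comes from a C7 malonate. The carbocycle is then cut at C6–C7 and at C5=C10.
- Forward: a glycidol-derived C7–C10/C14 fragment carrying an alkylidene malonate (acceptor at C7) and a C10 ketone is annulated with (S)-citronellal to the cyclohexenone. Then C6 reduction, lactone closure, methylenation and the esters follow; the carbocycle forms first, the lactone second.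
- Enabling feature: ring carbon C6 is 1,4 to the lactone carbonyl C12 (through C7–C11) and 1,5 to ring carbon C10, and C6–C5 map onto the CHO/α-CH2 pair of citronellal, so one aldehyde can act first as acyl anion and then as enolate.
- Stereochemistry: C4 from (S)-citronellal; C8 from (S)-glycidol; C7 by equilibration trans to the C8 oxygen; C6 by hydride delivery trans to the C7 substituent.

Key step: step 9

Remark: atom labels follow eudesmane-type numbering of the target (ring C5=C10, C6, C7, C8, C9; C14 = CH2O on C10; side chain C4(C15)–C3–C2–C1 on C5; lactone C11, C12 (C=O), C13 (=CH2)); TBS = tert-butyldimethylsilyl, PMB = 4-methoxybenzyl, TMSE = 2-(trimethylsilyl)ethyl; compounds 1, 4, 10 and 15 are taken as commercial.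

**Step 1**
Reactants: 1 (S)-glycidol
Product: 3 (R)-2-{[(4-methoxybenzyl)oxy]methyl}oxirane, via sodium alkoxide 2 (not isolated)
Conditions: NaH, Bu4NI (cat.), THF/DMF, 0 °C to rt
Reagents that add atoms: 4-methoxybenzyl chloride, COc1ccc(CCl)cc1
Why: Williamson ether synthesis on the primary alkoxide; the Payne rearrangement of glycidol alkoxide is degenerate, so the epoxide stereocentre (future C8) is kept and only its CIP descriptor changes.

**Step 2**
Reactants: 4 2-bromoprop-2-en-1-ol; 3 PMB glycidyl ether
Product: 6 (4R)-5-[(4-methoxybenzyl)oxy]-2-methylidenepentane-1,4-diol, via dilithio reagent 5 (not isolated)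
Conditions: 4, t-BuLi (3 equiv), Et2O, −78 to 0 °C; then 3, BF3·OEt2, −78 °C; H2O
Reagents that add atoms: none
Why: Bromine–lithium exchange gives the O,C-dilithio vinyl reagent, which should open the epoxide at its unsubstituted carbon (BF3-assisted SN2 epoxide opening), so the carbinol stereocentre is not touched.

**Step 3**
Reactants: 6 diol
Product: 7 (4R)-1,4-bis(TBS-oxy)-5-[(4-methoxybenzyl)oxy]-2-methylidenepentane
Conditions: imidazole, DMF, rt
Reagents that add atoms: tert-butyldimethylsilyl chloride, CC(C)(C)[Si](C)(C)Cl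
Why: Standard silyl ether formation on the primary allylic and the secondary hydroxyl groups.

**Step 4**
Reactants: 7 bis-silyl PMB ether
Product: 8 (2R)-2,5-bis(TBS-oxy)-4-methylidenepentan-1-ol
Conditions: DDQ, CH2Cl2/pH 7 buffer, 0 °C
Reagents that add atoms: none
Why: Oxidative PMB ether cleavage with DDQ is selective for the electron-rich benzyl ether and leaves silyl ethers and the 1,1-disubstituted alkene alone.

**Step 5**
Reactants: 8 primary alcohol
Product: 9 (2R)-2,5-bis(TBS-oxy)-4-methylidenepentanal
Conditions: PhI(OAc)2, TEMPO (10 mol %), CH2Cl2, rt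
Reagents that add atoms: none
Why: TEMPO-catalysed oxidation under neutral conditions stops at the aldehyde and should not epimerise the α-silyloxy stereocentre.

**Step 6**
Reactants: 10 malonic acid
Product: 11 bis[2-(trimethylsilyl)ethyl] malonate
Conditions: DCC, DMAP (cat.), CH2Cl2, 0 °C to rt
Reagents that add atoms: 2-(trimethylsilyl)ethanol, C[Si](C)(C)CCO
Why: Steglich esterification; the TMSE esters are chosen because fluoride removes them later without touching acetates.

**Step 7**
Reactants: 9 aldehyde; 11 bis-TMSE malonate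
Product: 12 bis-TMSE 2-[(2R)-2,5-bis(TBS-oxy)-4-methylidenepentylidene]malonate
Conditions: TiCl4, pyridine, THF, 0 °C to rt
Reagents that add atoms: none
Why: Knoevenagel condensation under Lehnert conditions, which are used for α-alkoxy aldehydes without epimerisation; the symmetrical malonate removes any E/Z question.

**Step 8**
Reactants: 12 alkylidene malonate
Product: 14 bis-TMSE 2-[(2R)-2,5-bis(TBS-oxy)-4-oxopentylidene]malonate, via ozonide 13 (not isolated)
Conditions: O3, CH2Cl2, −78 °C; then PPh3
Reagents that add atoms: ozone, [O-][O+]=O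
Why: Ozonolysis; the electron-rich 1,1-disubstituted alkene should react much faster than the electron-poor alkylidene malonate, and the C10 ketone is unveiled only after the aldehyde has been consumed in step 7.

**Step 9**
Reactants: 14 keto alkylidene malonate; 15 (S)-citronellal
Product: 18 cyclohexenone (C6 ketone, C5=C10, C7 malonyl trans to 8-OTBS, 14-OTBS, citronellal side chain on C5), via diketone 16 (not isolated), via ketol 17 (not isolated)
Conditions: 3-benzyl-5-(2-hydroxyethyl)-4-methylthiazolium chloride (20 mol %), Et3N (0.4 equiv), 1,4-dioxane, 60 °C; then DBU (1.5 equiv), 60 °C, same flask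
Reagents that add atoms: none
Why: The thiazol-2-ylidene adds to the aldehyde of 15 to give the Breslow intermediate, whose C6 adds as an acyl anion to C7 of the doubly activated alkene of 14 (Stetter reaction) and releases the carbene, giving the C6/C10 1,5-diketone 16; DBU then enolises toward C5, the C5 enolate adds to the C10 ketone (ketol 17) and E1cB loss of water gives the conjugated, tetrasubstituted C5=C10 enone. The closest known reaction types are the thiazolium-catalysed Stetter addition of aliphatic aldehydes to alkylidene malonates, domino Stetter–aldol sequences, and the aldol-condensation half of a Robinson annulation. The one ring formed, the C5–C10 carbocycle, closes in the 6-(enolexo)-exo-trig mode. The new stereocentre C7 is α to the C6 ketone and should be set under thermodynamic control: its epimers equilibrate through the enolate and converge on the isomer with the malonyl group trans (diequatorial) to the C8 silyloxy group, so C8 controls C7, while C4 is β to the carbonyl and is not touched. The step needs Stetter addition to outrun benzoin formation (which is reversible), aldolisation through C5 and not C14 (C14 would have to attack the C6 ketone flanked by the malonyl-bearing C7, and ketol formation is reversible while the C5 path ends in the conjugated enone), and survival of the β-silyloxy group (a poor leaving group held equatorial); the C5=C10 geometry is fixed by the ring.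

**Step 10**
Reactants: 18 cyclohexenone
Product: 20 C1 aldehyde (side chain CH(CH3)CH2CH2CHO on C5), via ozonide 19 (not isolated)
Conditions: O3, pyridine, CH2Cl2, −78 °C; then PPh3
Reagents that add atoms: ozone, [O-][O+]=O
Why: Ozonolysis; the isolated trisubstituted alkene should react first, because the ring alkene is tetrasubstituted and deactivated by the C6 carbonyl.

**Step 11**
Reactants: 20 keto aldehyde
Product: 22 1,6-diacetate (6-OAc cis to the C7 malonyl group), via diol 21 (not isolated)
Conditions: LiBH(s-Bu)3, THF, −78 °C; AcOH; then Ac2O, pyridine, DMAP (cat.), 0 °C to rt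
Reagents that add atoms: acetic anhydride, CC(=O)OC(C)=O
Why: The bulky hydride should attack the C6 ketone from the face opposite the adjacent C7 malonyl group (as in the reduction of 2-alkylcyclohexanones to cis alcohols), giving the 6-hydroxyl cis to C7; the β,β-disubstituted enone blocks 1,4-reduction, the aldehyde is reduced as well, and immediate acetylation stops the 6-hydroxyl from lactonising.

**Step 12**
Reactants: 22 diacetate
Product: 24 trans-fused 8,12-lactone with 11-CO2H and free 14-OH (C11 epimers), via hydroxy diacid 23 (not isolated)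
Conditions: Bu4NF, AcOH, THF, 0 °C to rt; aq. KHSO4; then PPTS (cat.), toluene, 50 °C
Reagents that add atoms: none
Why: Fluoride removes both silyl ethers and both TMSE esters (β-elimination), and acid-catalysed lactonisation can then only involve the 8-hydroxyl because O6 is already acetylated; the C7/C8 trans relationship gives the trans-fused γ-lactone.

**Step 13**
Reactants: 24 α-carboxy lactone
Product: 26 α-methylene lactone with free 14-OH, via Mannich base 25 (not isolated)
Conditions: aq. HCHO, Et2NH, THF, rt; then AcOH, NaOAc, 70 °C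
Reagents that add atoms: formaldehyde, C=O
Why: Decarboxylative Mannich methylenation of a malonic half-acid (aminomethylation at C11, then loss of CO2 and amine), the classical route to α-methylene-γ-butyrolactones, which uses no strong base and should spare the acetates.

**Step 14**
Reactants: 26 allylic alcohol
Product: 27 target
Conditions: Et3N, DMAP (cat.), CH2Cl2, 0 °C
Reagents that add atoms: methacryloyl chloride, C=C(C)C(Cl)=O
Why: DMAP-catalysed acylation of the only free hydroxyl group, the primary allylic 14-OH.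

**Compound list**
1 | (S)-glycidol | OC[C@H]1CO1 | starting material
2 | sodium (S)-oxiran-2-ylmethanolate | [Na+].[O-]C[C@H]1CO1 | intermediate
3 | (R)-2-{[(4-methoxybenzyl)oxy]methyl}oxirane | COc1ccc(COC[C@H]2CO2)cc1 | intermediate
4 | 2-bromoprop-2-en-1-ol | OCC(Br)=C | starting material
5 | lithium 2-lithioprop-2-en-1-olate | [Li]OCC([Li])=C | intermediate
6 | (4R)-5-[(4-methoxybenzyl)oxy]-2-methylidenepentane-1,4-diol | C=C(CO)C[C@@H](O)COCc1ccc(OC)cc1 | intermediate
7 | (4R)-1,4-bis(TBS-oxy)-5-[(4-methoxybenzyl)oxy]-2-methylidenepentane | C=C(CO[Si](C)(C)C(C)(C)C)C[C@@H](O[Si](C)(C)C(C)(C)C)COCc1ccc(OC)cc1 | intermediate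
8 | (2R)-2,5-bis(TBS-oxy)-4-methylidenepentan-1-ol | C=C(CO[Si](C)(C)C(C)(C)C)C[C@@H](O[Si](C)(C)C(C)(C)C)CO | intermediate
9 | (2R)-2,5-bis(TBS-oxy)-4-methylidenepentanal | C=C(CO[Si](C)(C)C(C)(C)C)C[C@@H](O[Si](C)(C)C(C)(C)C)C=O | intermediate
10 | malonic acid | OC(=O)CC(=O)O | starting material
11 | bis[2-(trimethylsilyl)ethyl] malonate | C[Si](C)(C)CCOC(=O)CC(=O)OCC[Si](C)(C)C | intermediate
12 | bis-TMSE 2-[(2R)-2,5-bis(TBS-oxy)-4-methylidenepentylidene]malonate | C=C(CO[Si](C)(C)C(C)(C)C)C[C@@H](O[Si](C)(C)C(C)(C)C)C=C(C(=O)OCC[Si](C)(C)C)C(=O)OCC[Si](C)(C)C | intermediate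
13 | ozonide (1,2,4-trioxolane) of the methylidene group of 12 | CC(C)(C)[Si](C)(C)OCC1(C[C@@H](O[Si](C)(C)C(C)(C)C)C=C(C(=O)OCC[Si](C)(C)C)C(=O)OCC[Si](C)(C)C)OOCO1 | intermediate
14 | bis-TMSE 2-[(2R)-2,5-bis(TBS-oxy)-4-oxopentylidene]malonate | O=C(CO[Si](C)(C)C(C)(C)C)C[C@@H](O[Si](C)(C)C(C)(C)C)C=C(C(=O)OCC[Si](C)(C)C)C(=O)OCC[Si](C)(C)C | intermediate
15 | (S)-citronellal, (3S)-3,7-dimethyloct-6-enal | O=CC[C@@H](C)CCC=C(C)C | starting material
16 | Stetter adduct: C6/C10 1,5-diketone with the malonyl group on C7 (C7 epimers; C4 and C8 as in the target) | CC(C)=CCC[C@H](C)CC(=O)C(C(C(=O)OCC[Si](C)(C)C)C(=O)OCC[Si](C)(C)C)[C@H](O[Si](C)(C)C(C)(C)C)CC(=O)CO[Si](C)(C)C(C)(C)C | intermediate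
17 | ketol: 10-hydroxy-6-oxocyclohexane from C5-to-C10 aldol addition (C5, C7, C10 epimers) | CC(C)=CCC[C@H](C)C1C(=O)C(C(C(=O)OCC[Si](C)(C)C)C(=O)OCC[Si](C)(C)C)[C@H](O[Si](C)(C)C(C)(C)C)CC1(O)CO[Si](C)(C)C(C)(C)C | intermediate
18 | cyclohex-2-enone: C6 ketone, C5=C10, C5 bearing the (S)-6-methylhept-5-en-2-yl chain, C10 bearing CH2OTBS, C7 bis-TMSE malonyl trans to 8-OTBS (C4, C7, C8 as in the target) | CC(C)(C)[Si](C)(C)OCC1=C([C@@H](C)CCC=C(C)C)C(=O)[C@@H](C(C(=O)OCC[Si](C)(C)C)C(=O)OCC[Si](C)(C)C)[C@H](O[Si](C)(C)C(C)(C)C)C1 | intermediate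
19 | ozonide of the side-chain alkene of 18 | CC(C)(C)[Si](C)(C)OCC1=C([C@@H](C)CCC2OOC(C)(C)O2)C(=O)[C@@H](C(C(=O)OCC[Si](C)(C)C)C(=O)OCC[Si](C)(C)C)[C@H](O[Si](C)(C)C(C)(C)C)C1 | intermediate
20 | keto aldehyde: as 18 with the side chain ending in C1HO | CC(C)(C)[Si](C)(C)OCC1=C([C@@H](C)CCC=O)C(=O)[C@@H](C(C(=O)OCC[Si](C)(C)C)C(=O)OCC[Si](C)(C)C)[C@H](O[Si](C)(C)C(C)(C)C)C1 | intermediate
21 | 1,6-diol: 6-OH cis to the C7 malonyl group, trans to 8-OTBS | CC(C)(C)[Si](C)(C)OCC1=C([C@@H](C)CCCO)[C@@H](O)[C@@H](C(C(=O)OCC[Si](C)(C)C)C(=O)OCC[Si](C)(C)C)[C@H](O[Si](C)(C)C(C)(C)C)C1 | intermediate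
22 | 1,6-diacetate of 21 | CC(C)(C)[Si](C)(C)OCC1=C([C@@H](C)CCCOC(C)=O)[C@@H](OC(C)=O)[C@@H](C(C(=O)OCC[Si](C)(C)C)C(=O)OCC[Si](C)(C)C)[C@H](O[Si](C)(C)C(C)(C)C)C1 | intermediate
23 | hydroxy diacid: 8-OH, 14-OH, C7 malonic acid, 1,6-diacetate | OCC1=C([C@@H](C)CCCOC(C)=O)[C@@H](OC(C)=O)[C@@H](C(C(=O)O)C(=O)O)[C@H](O)C1 | intermediate
24 | trans-fused 8,12-lactone with 11-CO2H, 14-OH, 1,6-diacetate (C11 epimers) | OCC1=C([C@@H](C)CCCOC(C)=O)[C@@H](OC(C)=O)[C@H]2C(C(=O)O)C(=O)O[C@@H]2C1 | intermediate
25 | Mannich base: 24 with CH2NEt2 on C11 | OCC1=C([C@@H](C)CCCOC(C)=O)[C@@H](OC(C)=O)[C@H]2C(CN(CC)CC)(C(=O)O)C(=O)O[C@@H]2C1 | intermediate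
26 | 14-hydroxy α-methylene lactone (target lacking the methacryloyl group) | OCC1=C([C@@H](C)CCCOC(C)=O)[C@@H](OC(C)=O)[C@H]2C(=C)C(=O)O[C@@H]2C1 | intermediate
27 | target, (4S,6S,7S,8R) in the numbering above | C=C(C)C(=O)OCC1=C([C@@H](C)CCCOC(C)=O)[C@@H](OC(C)=O)[C@H]2C(=C)C(=O)O[C@@H]2C1 | target

**Step count and risks**
Total: 14 steps. Longest linear sequence: 13 steps (steps 1–5 and 7–14, from 1).

Most likely to fail:

1. Step 9. The carbene-mediated conjugate addition may be slower than base-induced migration of the alkylidene malonate double bond toward the silyloxy carbon (loss of the C8 stereocentre). After DBU is added, β-elimination of the C8 silyloxy group followed by aromatisation, or partial aldolisation through C14, may compete. The fallback separates the two bond formations and uses a nitronate in place of the carbene; it sets out from 15 and 14. Compound 15 is reduced (NaBH4, MeOH) to (S)-citronellol F1, converted (I2, PPh3, imidazole) into (S)-citronellyl iodide F2 and then (NaNO2, DMF) into the nitroalkane F3. The nitronate of F3 (catalytic tetramethylguanidine, MeCN, 0 °C) should add to C7 of 14 to give the nitro malonate F4. A buffered reductive Nef reaction (NaOMe, then aqueous TiCl3/NH4OAc) should unveil diketone 16, which is isolated and cyclised separately with DBU at the lowest workable temperature, returning to the route at 18.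

2. Step 7. The Lewis acid/pyridine conditions may epimerise the α-silyloxy aldehyde or move the new double bond out of conjugation. The fallback builds the alkylidene malonate by alkylation and selenoxide elimination and sets out from 8. Alcohol 8 is converted (Tf2O, 2,6-lutidine, −78 °C) into the triflate F5, which alkylates the sodium salt of 11 (NaH, THF) to give the alkyl malonate F6. Selenenylation (NaH, then PhSeBr, −78 °C) gives the selenide F7, and oxidation (H2O2, CH2Cl2, 0 °C) gives the selenoxide F8. Its syn-elimination can only take a hydrogen from C7 and returns to the route at 12.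

3. Step 11. Hydride delivery at C6 may show poor facial selectivity, or the free 6-hydroxyl may lactonise onto the malonate before it is acetylated. The fallback accepts the other epimer and inverts it; it sets out from 20. Luche reduction (NaBH4, CeCl3·7H2O, MeOH, −78 °C) should favour the equatorial alcohol, the 6-epi-diol F9. A Mitsunobu reaction with acetic acid (PPh3, diisopropyl azodicarboxylate, AcOH, THF) should then acetylate C1–OH and install the C6 acetate with inversion, returning to the route at 22.

**Further compounds**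
F1 | step 9 | (3S)-3,7-dimethyloct-6-en-1-ol | OCC[C@@H](C)CCC=C(C)C
F2 | step 9 | (6S)-8-iodo-2,6-dimethyloct-2-ene | ICC[C@@H](C)CCC=C(C)C
F3 | step 9 | (6S)-2,6-dimethyl-8-nitrooct-2-ene | [O-][N+](=O)CC[C@@H](C)CCC=C(C)C
F4 | step 9 | nitro analogue of 16 (NO2 and H on C6 in place of the ketone oxygen; C6, C7 epimers) | CC(C)=CCC[C@H](C)CC([N+](=O)[O-])C(C(C(=O)OCC[Si](C)(C)C)C(=O)OCC[Si](C)(C)C)[C@H](O[Si](C)(C)C(C)(C)C)CC(=O)CO[Si](C)(C)C(C)(C)C
F5 | step 7 | trifluoromethanesulfonate of 8 | C=C(CO[Si](C)(C)C(C)(C)C)C[C@@H](O[Si](C)(C)C(C)(C)C)COS(=O)(=O)C(F)(F)F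
F6 | step 7 | bis-TMSE 2-[2,5-bis(TBS-oxy)-4-methylidenepentyl]malonate (silyloxy carbon as in 8) | C=C(CO[Si](C)(C)C(C)(C)C)C[C@@H](O[Si](C)(C)C(C)(C)C)CC(C(=O)OCC[Si](C)(C)C)C(=O)OCC[Si](C)(C)C
F7 | step 7 | 2-(phenylselanyl) derivative of F6 | C=C(CO[Si](C)(C)C(C)(C)C)C[C@@H](O[Si](C)(C)C(C)(C)C)CC([Se]c1ccccc1)(C(=O)OCC[Si](C)(C)C)C(=O)OCC[Si](C)(C)C
F8 | step 7 | selenoxide of F7 | C=C(CO[Si](C)(C)C(C)(C)C)C[C@@H](O[Si](C)(C)C(C)(C)C)CC([Se](=O)c1ccccc1)(C(=O)OCC[Si](C)(C)C)C(=O)OCC[Si](C)(C)C
F9 | step 11 | 6-epi-diol (6-OH trans to the C7 malonyl group) | CC(C)(C)[Si](C)(C)OCC1=C([C@@H](C)CCCO)[C@H](O)[C@@H](C(C(=O)OCC[Si](C)(C)C)C(=O)OCC[Si](C)(C)C)[C@H](O[Si](C)(C)C(C)(C)C)C1
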